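**Retrosynthetic overview**

1. Numbering used: ring A is the bromocyclohexane C6–C11 (C6 fusion CH, C7 O-bearing quaternary carbon, C10 CHBr, C11 CMe2); ring B is the oxepane C7–O–C2(=C1HBr)–C3(Me)–C4–C5–C6 with the C3–C4 epoxide. The (E)-bromomethylidene group comes from lactone 16 by dibromomethylenation and site-selective hydrodebromination, the lactone oxygen from Baeyer–Villiger insertion into the C2–C7 bond of an epoxy decalone, and C10–Br from a ring-A bromoalkene by hydrogen-atom-transfer hydrogenation.
2. Key disconnection: the ring-fusion bond C6–C7, formed by an enantioselective intramolecular enol Michael addition that closes ring A; an aldol condensation closes a carbocyclic ring B in the same flask, starting from the acyclic dioxo-enal 9.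
3. Enabling feature: the ring oxygen lies between the quaternary C7 and C2, which is the pattern a Baeyer–Villiger oxidation leaves. With a C2–C7 carbon–carbon bond in its place (absent from the target, cleaved in step 8), C7 is the α-carbon of a C2 ketone and C6 the β-carbon of a C4 carbonyl, a 1,5-dicarbonyl relation across C6–C7; C3=C4 is then an enone that brings in the epoxide.
4. Ring order: ring A and carbocyclic ring B together (step 4), oxirane (step 6), ring B expanded to the seven-membered lactone (step 8).
5. Precursor 9 is assembled from 2,2-dimethylbut-3-enoic acid, 2-methylpent-1-en-3-one and crotonaldehyde by ketone synthesis, Mukaiyama–Michael addition and cross-metathesis.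

Key step: step 4

Remark: the sense of induction of the chiral phosphoric acid in step 4 cannot be fixed on paper; (R)-TRIP, (R)-3,3'-bis(2,4,6-triisopropylphenyl)-1,1'-binaphthyl-2,2'-diyl hydrogen phosphate, is written, and its enantiomer takes its place if the cyclisation favours the mirror-image series.

**Step 1**
Reactants: 1 2,2-dimethylbut-3-enoic acid
Product: 3 3,3-dimethylpent-4-en-2-one, via dilithium gem-diolate 2 (not isolated)
Conditions: MeLi (2.2 equiv), Et2O, 0 °C to rt; then aq. NH4Cl
Reagents that add atoms: methyllithium, [Li]C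
Why: addition of an alkyllithium to a lithium carboxylate (carboxylic acid to methyl ketone synthesis) stops at the dilithium gem-diolate 2, which gives the ketone only on hydrolysis, and the quaternary α-carbon excludes enolisation or conjugation of the vinyl group.

**Step 2**
Reactants: 3 3,3-dimethylpent-4-en-2-one; 4 2-methylpent-1-en-3-one
Product: 7 4,8,8-trimethyldec-9-ene-3,7-dione (racemic at C4), via silyl enol ether 5 (not isolated), via silylated Michael adduct 6 (not isolated)
Conditions: LiN(i-Pr)2, THF, −78 °C, then Me3SiCl; solvent switch; 4, Sc(OTf)3 (5 mol%), CH2Cl2, −78 to 0 °C; 1 M HCl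
Reagents that add atoms: chlorotrimethylsilane, C[Si](C)(C)Cl (its silicon stays only in 5 and 6 and is lost on hydrolysis)
Why: Mukaiyama–Michael addition, regiodefined because ketone 3 has a single enolisable position, to the unhindered β-carbon of the α-methyl vinyl ketone 4; the stereocentre formed at C4 need not be controlled because it is enolised in step 4.

**Step 3**
Reactants: 7 4,8,8-trimethyldec-9-ene-3,7-dione; 8 (E)-but-2-enal (crotonaldehyde)
Product: 9 (E)-4,4,8-trimethyl-5,9-dioxoundec-2-enal
Conditions: second-generation Hoveyda–Grubbs catalyst RuCl2(H2IMes)(=CH-C6H4-2-O-i-Pr) (5 mol%), 8 (5 equiv), CH2Cl2, 40 °C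
Reagents that add atoms: none
Why: olefin cross-metathesis between a vinyl group on a quaternary carbon, which cannot homodimerise, and an excess of an electron-poor partner should give the (E)-enal under thermodynamic control, with propene as the only coproduct and both ketones untouched.

**Step 4**
Reactants: 9 (E)-4,4,8-trimethyl-5,9-dioxoundec-2-enal
Product: 12 (4aR,8aR)-2,5,5,8a-tetramethyl-4a,5,8,8a-tetrahydronaphthalene-1,6(4H,7H)-dione, via Michael adduct 10 (not isolated), via aldol 11 (not isolated)
Conditions: (R)-TRIP (10 mol%), PhMe, 50 °C; then p-TsOH·H2O (10 mol%), 80 °C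
Reagents that add atoms: none
Why: Proposed new method: the chiral phosphoric acid is expected to enolise the C9 ketone of 9 towards C8 (the more substituted enol), to hold this enol and the enal carbonyl by two hydrogen bonds and so to deliver C8 to the enal β-carbon C3, which forms the C3–C8 bond (C6–C7 of the target) and ring A and gives 10, whose aldehyde then condenses with the ethyl ketone α-carbon C10 (aldol 11, dehydration) to close the carbocyclic ring B. The closest known reaction type is Brønsted acid enol catalysis, in which chiral phosphoric acids add the more substituted enol of α-branched cyclic ketones to enones to build quaternary stereocentres that are then carried through a Robinson annulation; new here are the ring-closing version, the acyclic ketone and the enal acceptor. Ring A closes in a 6-exo-trig mode (enol carbon onto the enal β-carbon) and ring B in a 6-(enolendo)-exo-trig aldol addition followed by loss of water. The absolute configuration at C8a and C4a is set by the phosphate, which blocks one enantioface of the hydrogen-bonded enol–enal pair, and their trans relation follows from a chair transition state in which the phosphate-bound enol unit sits equatorial and anti to the quaternary C4 while the small methyl group takes the axial site. Regioselectivity is secured because only the C8 enol can reach the acceptor through a six-membered transition state (the C10 enol would have to close an eight-membered ring), and chemoselectivity over aldol closure of the 1,5-diketone because the C5 carbonyl is a hindered tert-alkyl ketone whose aldol adduct forms reversibly and cannot dehydrate without severe strain. The racemic C8 centre of 9 is erased on enolisation, so both enantiomers of 9 should converge on 12.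

**Step 5**
Reactants: 12 (4aR,8aR)-2,5,5,8a-tetramethyl-4a,5,8,8a-tetrahydronaphthalene-1,6(4H,7H)-dione
Product: 13 (4aS,8aR)-6-bromo-2,5,5,8a-tetramethyl-4a,5,8,8a-tetrahydronaphthalen-1(4H)-one
Conditions: (PhO)3P, Br2, Et3N, CH2Cl2, −60 °C to reflux
Reagents that add atoms: bromine, BrBr
Why: conversion of an enolisable ketone into a vinyl bromide with triphenyl phosphite dibromide and triethylamine, regiodefined because the C6 ketone can enolise only towards C7 and chemoselective because the C1 carbonyl is conjugated, has no α-hydrogen and is flanked by a quaternary carbon; no stereocentre is touched (the changed C4a descriptor is a priority effect).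

**Step 6**
Reactants: 13 (4aS,8aR)-6-bromo-2,5,5,8a-tetramethyl-4a,5,8,8a-tetrahydronaphthalen-1(4H)-one
Product: 14 (2S,3S,4aS,8aR)-6-bromo-2,3-epoxy-2,5,5,8a-tetramethyl-2,3,4,4a,5,8-hexahydronaphthalen-1(8aH)-one
Conditions: 30% aq. H2O2, NaOH, MeOH, 0 °C
Reagents that add atoms: hydrogen peroxide, OO
Why: Weitz–Scheffer nucleophilic epoxidation, in which hydroperoxide should add axially to C3 of the rigid trans-fused enone from the α-face, opposite to the axial 8a-methyl group, and the enolate closes the oxirane on the same face, setting C2 and C3 (epoxide anti to the angular methyl) while the bromoalkene is inert.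

**Step 7**
Reactants: 14 (2S,3S,4aS,8aR)-6-bromo-2,3-epoxy-2,5,5,8a-tetramethyl-2,3,4,4a,5,8-hexahydronaphthalen-1(8aH)-one
Product: 15 (2S,3S,4aS,6R,8aR)-6-bromo-2,3-epoxy-2,5,5,8a-tetramethyl-3,4,4a,5,6,7,8,8a-octahydronaphthalen-1(2H)-one
Conditions: Mn(dpm)3 (10 mol%), PhSiH3, t-BuOOH, i-PrOH, 22 °C
Reagents that add atoms: none
Why: metal-hydride hydrogen atom transfer hydrogenation, which reduces alkenyl halides without hydrogenolysis: a hydrogen atom adds to C7, and the α-bromo radical at C6 should take the second hydrogen axially from the α-face, away from the axial 5β- and 8a-methyl groups, so that bromine ends equatorial (6R, the thermodynamically preferred epimer).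

**Step 8**
Reactants: 15 (2S,3S,4aS,6R,8aR)-6-bromo-2,3-epoxy-2,5,5,8a-tetramethyl-3,4,4a,5,6,7,8,8a-octahydronaphthalen-1(2H)-one
Product: 16 (3S,4S,5aR,7R,9aR)-7-bromo-3,4-epoxy-3,6,6,9a-tetramethyl-4,5,5a,6,7,8,9,9a-octahydro-1-benzoxepin-2(3H)-one
Conditions: m-CPBA, NaHCO3, CH2Cl2, 25 °C
Reagents that add atoms: 3-chloroperoxybenzoic acid, OOC(=O)c1cccc(Cl)c1
Why: Baeyer–Villiger oxidation, in which the fully alkyl-substituted C8a is expected to migrate in preference to the strained, inductively deactivated oxiranyl carbon and does so with retention, so oxygen enters the C1–C8a bond, the temporary carbon–carbon bond is cleaved and the quaternary centre keeps its configuration.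

**Step 9**
Reactants: 16 (3S,4S,5aR,7R,9aR)-7-bromo-3,4-epoxy-3,6,6,9a-tetramethyl-4,5,5a,6,7,8,9,9a-octahydro-1-benzoxepin-2(3H)-one
Product: 17 (3S,4S,5aR,7R,9aR)-7-bromo-2-(dibromomethylidene)-3,4-epoxy-3,6,6,9a-tetramethyldecahydro-1-benzoxepine
Conditions: [Ph3PCHBr2]Br, KOt-Bu, PhMe, 0 °C; then 16, 90 °C
Reagents that add atoms: (dibromomethyl)triphenylphosphonium bromide, BrC(Br)[P+](c1ccccc1)(c1ccccc1)c1ccccc1.[Br-]
Why: Wittig-type dihalomethylenation of a lactone carbonyl, a reaction established for lactones that carry an α-oxygen substituent as 16 does, run with the preformed ylide so that no Ph3PBr2 or zinc halide is present to open the epoxide; no stereocentre is involved.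

**Step 10**
Reactants: 17 (3S,4S,5aR,7R,9aR)-7-bromo-2-(dibromomethylidene)-3,4-epoxy-3,6,6,9a-tetramethyldecahydro-1-benzoxepine
Product: 18 (3S,4S,5aR,7R,9aR)-7-bromo-2-[(E)-bromomethylidene]-3,4-epoxy-3,6,6,9a-tetramethyldecahydro-1-benzoxepine (CNP0375295.2)
Conditions: Pd(PPh3)4 (5 mol%), Bu3SnH (1.05 equiv), PhH, 20 °C, dark
Reagents that add atoms: none
Why: palladium-catalysed mono-hydrogenolysis of a 1,1-dibromoalkene with tributyltin hydride, in which zerovalent palladium should insert into the less hindered C–Br bond, here the one cis to the ring oxygen and trans to the quaternary epoxide carbon C3, so that the bromine left behind is trans to oxygen ((E)-geometry), while the secondary alkyl bromide and the epoxide are not attacked without a radical initiator.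

**Compound list**

1 | 2,2-dimethylbut-3-enoic acid | C=CC(C)(C)C(=O)O | starting material
2 | dilithium 3,3-dimethylpent-4-ene-2,2-diolate | CC([O-])([O-])C(C)(C)C=C.[Li+].[Li+] | intermediate (not isolated)
3 | 3,3-dimethylpent-4-en-2-one | CC(=O)C(C)(C)C=C | intermediate
4 | 2-methylpent-1-en-3-one | CCC(=O)C(C)=C | starting material
5 | (3,3-dimethylpenta-1,4-dien-2-yl)oxytrimethylsilane | C=C(O[Si](C)(C)C)C(C)(C)C=C | intermediate (not isolated)
6 | trimethyl[(4,8,8-trimethyl-7-oxodeca-3,9-dien-3-yl)oxy]silane (E/Z mixture) | CCC(O[Si](C)(C)C)=C(C)CCC(=O)C(C)(C)C=C | intermediate (not isolated)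
7 | 4,8,8-trimethyldec-9-ene-3,7-dione (racemic) | CCC(=O)C(C)CCC(=O)C(C)(C)C=C | intermediate
8 | (E)-but-2-enal | C/C=C/C=O | starting material
9 | (E)-4,4,8-trimethyl-5,9-dioxoundec-2-enal (racemic) | CCC(=O)C(C)CCC(=O)C(C)(C)/C=C/C=O | intermediate
10 | 2-[(1R,2R)-2,6,6-trimethyl-5-oxo-2-propanoylcyclohexyl]acetaldehyde | CC1(C)C(=O)CC[C@@](C)(C(=O)CC)[C@@H]1CC=O | intermediate (not isolated)
11 | (4aR,8aR)-3-hydroxy-2,5,5,8a-tetramethyloctahydronaphthalene-1,6-dione (mixture at C2 and C3) | CC1(C)C(=O)CC[C@@]2(C)C(=O)C(C)C(O)C[C@H]12 | intermediate (not isolated)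
12 | (4aR,8aR)-2,5,5,8a-tetramethyl-4a,5,8,8a-tetrahydronaphthalene-1,6(4H,7H)-dione (trans-fused) | CC1(C)C(=O)CC[C@@]2(C)C(=O)C(C)=CC[C@H]12 | intermediate
13 | (4aS,8aR)-6-bromo-2,5,5,8a-tetramethyl-4a,5,8,8a-tetrahydronaphthalen-1(4H)-one | CC1(C)C(Br)=CC[C@@]2(C)C(=O)C(C)=CC[C@H]12 | intermediate
14 | (2S,3S,4aS,8aR)-6-bromo-2,3-epoxy-2,5,5,8a-tetramethyl-2,3,4,4a,5,8-hexahydronaphthalen-1(8aH)-one (epoxide anti to 8a-methyl) | CC1(C)C(Br)=CC[C@@]2(C)C(=O)[C@@]3(C)O[C@H]3C[C@H]12 | intermediate
15 | (2S,3S,4aS,6R,8aR)-6-bromo-2,3-epoxy-2,5,5,8a-tetramethyl-3,4,4a,5,6,7,8,8a-octahydronaphthalen-1(2H)-one (equatorial bromine) | CC1(C)[C@H](Br)CC[C@@]2(C)C(=O)[C@@]3(C)O[C@H]3C[C@H]12 | intermediate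
16 | (3S,4S,5aR,7R,9aR)-7-bromo-3,4-epoxy-3,6,6,9a-tetramethyl-4,5,5a,6,7,8,9,9a-octahydro-1-benzoxepin-2(3H)-one | CC1(C)[C@H](Br)CC[C@@]2(C)OC(=O)[C@@]3(C)O[C@H]3C[C@H]12 | intermediate
17 | (3S,4S,5aR,7R,9aR)-7-bromo-2-(dibromomethylidene)-3,4-epoxy-3,6,6,9a-tetramethyldecahydro-1-benzoxepine | CC1(C)[C@H](Br)CC[C@@]2(C)OC(=C(Br)Br)[C@@]3(C)O[C@H]3C[C@H]12 | intermediate
18 | (3S,4S,5aR,7R,9aR)-7-bromo-2-[(E)-bromomethylidene]-3,4-epoxy-3,6,6,9a-tetramethyldecahydro-1-benzoxepine | CC1(C)[C@H](Br)CC[C@@]2(C)O/C(=C/Br)[C@@]3(C)O[C@H]3C[C@H]12 | target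

**Step count and risks**

Total step count: 10. Longest linear sequence: 10 steps (1 to 18); 4 and 8 enter as purchased building blocks.

The three steps most likely to fail:

Step 4 (proposed new method). The phosphoric acid may discriminate the enantiofaces poorly, closure may run through the alternative chair to the cis-fused series, or the 1,5-diketone may undergo aldol closure before the Michael addition. The fallback uses auxiliary-controlled known chemistry and sets out from 7. Cross-metathesis with methyl acrylate would give methyl (E)-4,4,8-trimethyl-5,9-dioxoundec-2-enoate F1. Condensation of the ethyl ketone (the tert-alkyl ketone is too hindered) with (S)-1-phenylethylamine (or its antipode, as the sense of induction requires) would give the imine methyl (E)-4,4,8-trimethyl-5-oxo-9-{[(1S)-1-phenylethyl]imino}undec-2-enoate F2. On heating, its tetrasubstituted secondary enamine tautomer should add to the enoate in an intramolecular aza-ene-type Michael addition, the established auxiliary method for quaternary centres from α-branched ketones, to give the ring-closed imine methyl 2-[(1S,2R)-2,6,6-trimethyl-5-oxo-2-{N-[(1S)-1-phenylethyl]propanimidoyl}cyclohexyl]acetate F3. Aqueous acetic acid would hydrolyse it to the keto ester methyl 2-[(1R,2R)-2,6,6-trimethyl-5-oxo-2-propanoylcyclohexyl]acetate F4. Claisen (Dieckmann-type) condensation with KOt-Bu would close ring B as (4aR,8aR)-2,5,5,8a-tetramethylhexahydronaphthalene-1,3,6-trione F5. O-Triflation at the less hindered C3 oxygen would give (4aR,8aR)-2,5,5,8a-tetramethyl-1,6-dioxo-1,4,4a,5,6,7,8,8a-octahydronaphthalen-3-yl trifluoromethanesulfonate F6, and reduction of its C–O bond with Pd(OAc)2, PPh3, HCO2H and Et3N comes back to the route at 12.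

Step 9. The ylide may fail to add to the hindered lactone carbonyl, or phosphorus and bromide species may open the epoxide. The fallback sets out from 16. Petasis methylenation (Cp2TiMe2, PhMe, 70 °C) would give the exocyclic enol ether (3S,4S,5aR,7R,9aR)-7-bromo-3,4-epoxy-3,6,6,9a-tetramethyl-2-methylidenedecahydro-1-benzoxepine F7. Bromine addition at −78 °C would give 2,7-dibromo-2-(bromomethyl)-3,4-epoxy-3,6,6,9a-tetramethyldecahydro-1-benzoxepine F8, and DBU would dehydrobrominate it to 7-bromo-2-(bromomethylidene)-3,4-epoxy-3,6,6,9a-tetramethyldecahydro-1-benzoxepine (E/Z mixture, of no consequence) F9. A second bromine addition would give 2,7-dibromo-2-(dibromomethyl)-3,4-epoxy-3,6,6,9a-tetramethyldecahydro-1-benzoxepine F10, and a second dehydrobromination comes back to the route at 17.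

Step 10. Oxidative addition may occur at the wrong C–Br bond (leading to the (Z)-isomer), reduction may run on to the methylidene compound, or the ring bromine may be lost by a radical chain. The fallback sets out from 17. Bromine–lithium exchange with n-BuLi at −105 °C in THF/Et2O/pentane is directed to the bromine cis to the ring oxygen by O–Li coordination and by the lower hindrance of that site. It would give the α-bromoalkenyllithium (lithium cis to the ring oxygen) F11, which is protonated in place with MeOH with retention and comes back to the route at 18.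

**Further compounds**

F1 | step 4 | methyl (E)-4,4,8-trimethyl-5,9-dioxoundec-2-enoate | CCC(=O)C(C)CCC(=O)C(C)(C)/C=C/C(=O)OC
F2 | step 4 | methyl (E)-4,4,8-trimethyl-5-oxo-9-{[(1S)-1-phenylethyl]imino}undec-2-enoate | CCC(=N[C@@H](C)c1ccccc1)C(C)CCC(=O)C(C)(C)/C=C/C(=O)OC
F3 | step 4 | methyl 2-[(1S,2R)-2,6,6-trimethyl-5-oxo-2-{N-[(1S)-1-phenylethyl]propanimidoyl}cyclohexyl]acetate | CC1(C)C(=O)CC[C@@](C)(C(CC)=N[C@@H](C)c2ccccc2)[C@@H]1CC(=O)OC
F4 | step 4 | methyl 2-[(1R,2R)-2,6,6-trimethyl-5-oxo-2-propanoylcyclohexyl]acetate | CC1(C)C(=O)CC[C@@](C)(C(=O)CC)[C@@H]1CC(=O)OC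
F5 | step 4 | (4aR,8aR)-2,5,5,8a-tetramethylhexahydronaphthalene-1,3,6-trione | CC1(C)C(=O)CC[C@@]2(C)C(=O)C(C)C(=O)C[C@H]12
F6 | step 4 | (4aR,8aR)-2,5,5,8a-tetramethyl-1,6-dioxo-1,4,4a,5,6,7,8,8a-octahydronaphthalen-3-yl trifluoromethanesulfonate | CC1(C)C(=O)CC[C@@]2(C)C(=O)C(C)=C(OS(=O)(=O)C(F)(F)F)C[C@H]12
F7 | step 9 | (3S,4S,5aR,7R,9aR)-7-bromo-3,4-epoxy-3,6,6,9a-tetramethyl-2-methylidenedecahydro-1-benzoxepine | CC1(C)[C@H](Br)CC[C@@]2(C)OC(=C)[C@@]3(C)O[C@H]3C[C@H]12
F8 | step 9 | 2,7-dibromo-2-(bromomethyl)-3,4-epoxy-3,6,6,9a-tetramethyldecahydro-1-benzoxepine (C2 epimers) | CC1(C)[C@H](Br)CC[C@@]2(C)OC(Br)(CBr)[C@@]3(C)O[C@H]3C[C@H]12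
F9 | step 9 | 7-bromo-2-(bromomethylidene)-3,4-epoxy-3,6,6,9a-tetramethyldecahydro-1-benzoxepine (E/Z mixture) | CC1(C)[C@H](Br)CC[C@@]2(C)OC(=CBr)[C@@]3(C)O[C@H]3C[C@H]12
F10 | step 9 | 2,7-dibromo-2-(dibromomethyl)-3,4-epoxy-3,6,6,9a-tetramethyldecahydro-1-benzoxepine (C2 epimers) | CC1(C)[C@H](Br)CC[C@@]2(C)OC(Br)(C(Br)Br)[C@@]3(C)O[C@H]3C[C@H]12
F11 | step 10 | α-bromoalkenyllithium derived from 17 (lithium cis to the ring oxygen) | CC1(C)[C@H](Br)CC[C@@]2(C)O/C(=C(/Br)[Li])[C@@]3(C)O[C@H]3C[C@H]12
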